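Take larch, the first run, and ask how fast its electrophile goes, what slows it, and what that slowing leaves at the end.

| flask | electrophile | free base | protonated nucleophile | protic impurity | remark | time |
|---|---|---|---|---|---|---|
| larch | 1 M | 1.8 M | 0.90 M | 0.20 M | run made earlier |  |
| cedar | 1 M | 1.7 M | 0.90 M | 0.20 M | run made earlier |  |
| ash | 1 M | 2.4 M | 0.90 M | 0.20 M | run made earlier |  |
| theta | 1.0 M | 1.50 M | 0.900 M | 0.200 M |  | 25 h |
| eta | 1.0 M | 2.20 M | 0.900 M | 0.200 M |  | 25 h |

| run | time / h | electrophile / % | target / % |
|---|---|---|---|
| larch | 2.00 | 25.6 | 65.5 |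
| larch | 4.00 | 23.6 | 60.9 |
| larch | 8.00 | 23.2 | 51.2 |
| larch | 12.0 | 22.9 | 45.1 |
| larch | 25.0 | 22.6 | 39.8 |
| cedar | 5.00 | 23.3 | 57.9 |
| cedar | 10.0 | 22.6 | 48.1 |
| cedar | 15.0 | 22.8 | 42.2 |
| cedar | 20.0 | 23.5 | 40.6 |
| cedar | 25.0 | 23.5 | 39.6 |
| ash | 5.00 | 22.9 | 58.3 |
| ash | 10.0 | 22.4 | 48.4 |
| ash | 15.0 | 23.1 | 43.1 |
| ash | 20.0 | 22.8 | 41.1 |
| ash | 25.0 | 23.5 | 39.5 |

(standard deviation of a reading: 0.5 percentage points)

- part of the electrophile that has reacted at the end, theta
- part of the electrophile that has reacted at the end, eta
- what raising the concentration of free base from its lowest to its highest value here does to the part of the electrophile that has reacted (changes below 5 percentage points count as none) (it rises / it falls / no change)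



In larch the electrophile falls at 0.372 M h⁻¹ on average up to 2.00 h, then at about 0.00400 M h⁻¹ up to 8.00 h, a reading with much scatter. That is a slowing by about 93.0. The electrophile's own shrinking gives a factor of about 3.91, so I put the remaining factor of about 23.8 on its partner.

My reckoning assumes that free base releases a nucleophile from the protonated nucleophile, that the whole charge of it gets used, and that the protic impurity competes for it. The three runs end with 23.2% of the electrophile left, so 0.768 M reacted. That leaves 0.132 M of the nucleophile for the impurity, and 34.0% of the impurity remains. Both rates carry the same nucleophile, which cancels in their ratio, so the two logarithms of what is left keep a fixed ratio. This gives 1.35, the selectivity factor: the logarithm of the electrophile left divided by the logarithm of the impurity left. Free base does not enter that ratio, so, taking the whole protonated nucleophile to be used in theta and eta as well, I expect 76.8% reacted in both.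

The forecast says 76% for theta, 77% for eta and no change, with the caution that “a threshold just below 1.7 M cannot be excluded”.

The flasks give 76.7% for theta and 76.8% for eta, a change of 0.011 percentage points: no change.

    electrophile + nucleophile → acid set free + target (k = 9.00 × 10⁻⁴ M⁻¹ s⁻¹)
    nucleophile + acid set free ⇌ protonated nucleophile, settled at all times (K = 30.0 M⁻¹)
    acid set free + free base ⇌ salt of the base, settled at all times (K = 36000 M⁻¹)
    nucleophile + protic impurity → quenched reagent (k = 6.70 × 10⁻⁴ M⁻¹ s⁻¹)
    acid set free + target → side product (k = 3.60 × 10⁻⁵ M⁻¹ s⁻¹)
    target ⇌ isomer of the product (K = 1.00, k = 2.00 × 10⁻⁵ s⁻¹)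

Eta ends with 34% of its impurity, and raising that to the power of the selectivity factor gives 23.0% of electrophile left. The neighbour flask is like eta but holds 0.080 M of protic impurity, and it ends with 26% of that impurity. The same power gives 15.7% of electrophile left. That neighbour flask holds 16.0%, so 84.0% has reacted, more than in eta.

(The readings are simulated for substances that don't exist, and the scatter is random.)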